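**Reading the constants.** No rate constant is given, so you take what the two earlier runs can give. The first thing they give is that the charge hardly shows: at 10.0 min, Sunday's run at 0.050 M holds 21.0 % isomer of the product A and Saturday's at 0.20 M holds 21.5 %, a gap of 0.5 percentage points against a scatter of 0.5 points. Percentages that stay put under a change of charge point to first-order steps, so the flask at 0.10 M, half of Saturday's charge, should end where Saturday's run ends.

| flask | substrate | remark | time |
|---|---|---|---|
| Sunday's | 0.050 M | run made earlier |  |
| Saturday's | 0.20 M | run made earlier |  |
| flask | 0.10 M |  | 10 min |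

| run | time / min | isomer of the product A / % | target / % |
|---|---|---|---|
| Sunday's | 0.500 | 6.0 | 6.7 |
| Sunday's | 1.50 | 11.3 | 5.9 |
| Sunday's | 3.00 | 16.8 | 5.0 |
| Sunday's | 4.00 | 19.2 | 5.4 |
| Sunday's | 6.00 | 19.8 | 4.7 |
| Sunday's | 8.00 | 20.3 | 4.5 |
| Sunday's | 10.0 | 21.0 | 4.8 |
| Saturday's | 0.833 | 6.9 | 6.4 |
| Saturday's | 1.33 | 10.8 | 5.4 |
| Saturday's | 2.00 | 14.4 | 4.6 |
| Saturday's | 3.00 | 17.1 | 4.9 |
| Saturday's | 4.00 | 18.7 | 4.8 |
| Saturday's | 6.00 | 20.5 | 5.8 |
| Saturday's | 10.0 | 21.5 | 5.2 |

(each reading ± 0.5 percentage points)

1. ratio of isomer of the product A to target at 0.40 s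
2. ratio of isomer of the product A to target at 15 s
3. ratio of isomer of the product A to target at 10 min

- the analysis behind the earlier runs scatters by 0.5 percentage points, standard deviation

**Flat ends.** On Sunday target leads at 0.500 min, with 6.7 % against 6.0 % of the isomer, and then sinks gently to 5.0 % by 3.00 min while the isomer climbs to 16.8 %, so I treat target as held in a fast balance and follow what that balance leaves free. From 6.00 min to 10.0 min Sunday's isomer gains 1.2 points while target goes from 4.7 % to 4.8 %, so the two barely move. Isomer of the product A per target, pooled over the last readings of both runs, comes to 4.25, and this end ratio is my figure for the flask at 10 min, its second digit soft with that scatter on so small a target. The two earlier questions lie before the first reading, and the end ratio does not reach them.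

**The forecast.** The forecast, expecting “a fast substrate–target pre-equilibrium with a slower isomer leak”, gives 0.02, 0.4 and 4.3; the flask gives 0.0190, 0.380 and 4.63.

    substrate ⇌ target (K = 0.0983, k = 0.0901 s⁻¹)
    target ⇌ isomer of the product A (K = 4.59, k = 0.0127 s⁻¹)
    isomer of the product A ⇌ substrate (k = 0.00272 s⁻¹)
    substrate ⇌ dormant form (K = 0.380, k = 0.0108 s⁻¹)
    target ⇌ isomer of the product B (K = 5.10, k = 0.00475 s⁻¹)

**Two relaxations.** Taking each step by itself, target and the isomer of the product A relax into each other with a half-life of 0.747 min, shorter than the 2.93 min between that isomer and substrate, and both are short against the 10 min of the flask. The flask's 4.63 stands close to the constant 4.59 of target to isomer, which for this pair is thermodynamic control, and a reading ten times later leaves the ratio nearly in place. The end ratio of 4.25 on the flask's 4.51 % of target gives 19.2 % of isomer, where 20.9 % stands. The neighbour flask at 0.40 M holds the same 4.51 % of target and ends at a ratio of 4.63, higher than the end ratio of 4.25.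

The readings come from a simulation for substances that don't exist; the scatter is artificial.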